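You hold two charges at one loading, 4.6 mol% of initiator on the free monomer, so autumn has 0.0290 M of initiator and noon 0.0920 M, and you must choose which to repeat for longer chains.

| setting | autumn | noon |
|---|---|---|
| free monomer | 0.63 M | 2.0 M |
| initiator | 4.6 mol% | 4.6 mol% |
| time | 8.0 d | 8.0 d |

    free monomer + initiator → living end + monomer in chains (k1 = 0.052 M⁻¹ min⁻¹)
    free monomer + living end → monomer in chains + living end, rate k2*[living end]*[free monomer] (k2 = 0.35 M⁻¹ min⁻¹)
    monomer in chains + living end → free monomer + living end, rate k3*[living end] as long as [monomer in chains] is above zero (k3 = 0.11 min⁻¹)
    living end → dead end (k4 = 0.0035 min⁻¹)

- the average divides the monomer in chains by the number of chains begun, living and dead together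
- run time (autumn): 8.0 d

1. which of the two ends with the longer chains by the average number of monomer units in a chain (chains begun, living or dead) ("neither" if they lie within 10%) (autumn / noon / neither)
2. average number of monomer units in a chain (chains begun, living or dead) at the end, autumn
3. average number of monomer units in a chain (chains begun, living or dead) at the end, noon

Steps 2 and 3 balance where c(free monomer) equals k3/k2, 0.314 M, the equilibrium monomer concentration. With free monomer at that level, initiator has a half-life by step 1 of 42.4 min, far shorter than the run, and the 8.0 d hold 58.2 half-lives of the living end (0.14 d each), so I reckon with chains begun from the whole initiator charge and dead by the end.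

A chain begun lives 286 min on average, so the charge supplies c(initiator)/k4 of living-end time. Taking the monomer used by step 1 as small, the excess of free monomer over the equilibrium level shrinks by a factor e for each unit of the growth count, k2·c(initiator)/k4 at the charge, which is 2.90 for autumn. At one loading the count scales with the charge of free monomer, so noon has 9.20. Autumn should therefore stop at 0.332 M with an average of 10.3, and noon at 0.314 M with 18.3, longer. I would charge noon and leave the time as it is.

The forecast also says noon, with 10.3 for autumn and 18.3 for noon, and holds of the level k3/k2 that the autumn charge “stalls just above it”.

The flask gives noon, with 10.4 for autumn and 18.3 for noon. The autumn average read 10.3 at 0.800 d, and 10.4 at 80.0 d was no different from its value at 8.00 d. Now take the noon flask recharged with 0.50 M of free monomer at the same loading. Scaling the autumn count by the charge gives 2.30, hence a stop at 0.333 M and an average of 7.26. That flask reads 7.39, with 66% of its free monomer still unbound.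

(The numbers belong to no real substance; the rest is arithmetic.)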